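**Retrosynthetic overview**
- The target is 5-O-caffeoyl-4-O-malonyl-(−)-quinic acid. The strategy rests on the C3–C4 bond of the cyclohexane ring: C3 and C4 carry a cis-diol whose C4 oxygen is trans to the C5 oxygen. Cutting this bond gives an open-chain 1,6-dialdehyde (C3 and C4 as CHO), which SmI2 pinacol coupling closes again; this is the only ring-forming step.
- The dialdehyde comes from a chiral-pool γ-lactone. C5 is bought in; C1 is set by allylation and then enolate hydroxylation anti to the trityloxymethyl group. The lactone is opened, O5 is silylated and C1-OH/CO2H are tied up as a dioxolanone, so no free O5-H can relactonise.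
- After ring closure, O5 is desilylated and caffeoylated while the cis-3,4-diol is masked as a transient phenylboronate. Equatorial O4 is then malonylated under borinic acid catalysis, and all protecting groups are removed under non-basic conditions.

Key step: step 9

Remark: atoms are numbered as in quinic acid (C1 quaternary carbinol, C7 its carboxyl carbon); (R)-5-(hydroxymethyl)dihydrofuran-2(3H)-one, the lactone of the D-glutamic acid series, is taken as the purchasable source of C5.

**Step 1**
Reactants: 1 (R)-5-(hydroxymethyl)dihydrofuran-2(3H)-one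
Product: 2 (R)-5-(trityloxymethyl)dihydrofuran-2(3H)-one
Conditions: TrCl, pyridine, DMAP (cat.), CH2Cl2, rt
Reagents that add atoms: trityl chloride ClC(c1ccccc1)(c1ccccc1)c1ccccc1
Why: Tritylation of the primary alcohol (SN1-type etherification) installs the bulky group that later shields one face of the lactone enolate; C5 comes unchanged from the chiral pool.

**Step 2**
Reactants: 2 (R)-5-(trityloxymethyl)dihydrofuran-2(3H)-one; 3 allyl bromide
Product: 4 (3S,5R)-3-allyl-5-(trityloxymethyl)dihydrofuran-2(3H)-one (3,5-trans isomer expected as the main product)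
Conditions: LiN(iPr)2, THF, −78 °C; then 3, −78 → −40 °C
Reagents that add atoms: none
Why: Lactone enolate alkylation with an allylic bromide should be clean at low temperature, with allyl entering mainly trans to the trityloxymethyl group; this centre is planarised again in step 3, so its configuration is of no consequence.

**Step 3**
Reactants: 4 (3S,5R)-3-allyl-5-(trityloxymethyl)dihydrofuran-2(3H)-one
Product: 5 (3S,5R)-3-allyl-3-hydroxy-5-(trityloxymethyl)dihydrofuran-2(3H)-one (OH trans and allyl cis to the trityloxymethyl group)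
Conditions: KN(SiMe3)2, THF, −78 °C; then 2-(phenylsulfonyl)-3-phenyloxaziridine, −78 °C; AcOH quench
Reagents that add atoms: 2-(phenylsulfonyl)-3-phenyloxaziridine O=S(=O)(c1ccccc1)N1OC1c1ccccc1
Why: Davis oxaziridine hydroxylation of the tetrasubstituted potassium enolate should deliver oxygen to the face opposite the C5 trityloxymethyl group, which sets the quaternary C1 with allyl (C2) cis to C4, as needed for the carboxyl to end up cis to O5.

**Step 4**
Reactants: 5 (3S,5R)-3-allyl-3-hydroxy-5-(trityloxymethyl)dihydrofuran-2(3H)-one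
Product: 8 (2S,4R)-2-allyl-4-(tert-butyldimethylsilyloxy)-2-hydroxy-5-(trityloxy)pentanoic acid, via lithium dihydroxy carboxylate 6 (not isolated), via silyl ester silyl ether 7 (not isolated)
Conditions: LiOH·H2O (1.1 equiv), THF/H2O, rt; evaporate, toluene azeotrope; TBSCl, imidazole, DMF, rt → 40 °C; then K2CO3 (cat.), MeOH/THF/H2O, 0 °C; pH 5 buffer
Reagents that add atoms: lithium hydroxide [Li+].[OH-]; tert-butyldimethylsilyl chloride C[Si](C)(Cl)C(C)(C)C
Why: Saponification gives a carboxylate that cannot relactonise while basic; TBSCl/imidazole then caps secondary O5 (the tertiary C1-OH is inert) and the labile silyl ester is hydrolysed selectively, a standard lactone to silyloxy-acid sequence that touches neither stereocentre.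

**Step 5**
Reactants: 8 (2S,4R)-2-allyl-4-(tert-butyldimethylsilyloxy)-2-hydroxy-5-(trityloxy)pentanoic acid
Product: 9 (S)-5-allyl-5-[(R)-2-(tert-butyldimethylsilyloxy)-3-(trityloxy)propyl]-2,2-dimethyl-1,3-dioxolan-4-one
Conditions: 2,2-dimethoxypropane, PPTS (cat.), acetone, rt
Reagents that add atoms: 2,2-dimethoxypropane COC(C)(C)OC
Why: Acid-catalysed ketalisation of the α-hydroxy acid closes the 2,2-dimethyl-1,3-dioxolan-4-one, masking C1-OH (which would otherwise form a five-membered lactol with the C4 aldehyde) and the carboxyl together under conditions the trityl and TBS ethers should tolerate.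

**Step 6**
Reactants: 9 (S)-5-allyl-5-[(R)-2-(tert-butyldimethylsilyloxy)-3-(trityloxy)propyl]-2,2-dimethyl-1,3-dioxolan-4-one
Product: 10 (S)-5-allyl-5-[(R)-2-(tert-butyldimethylsilyloxy)-3-hydroxypropyl]-2,2-dimethyl-1,3-dioxolan-4-one
Conditions: HCO2H/Et2O (1:1), 0 °C → rt, about 20 min; cold aq. NaHCO3
Reagents that add atoms: none
Why: Trityl ethers ionise (SN1 solvolysis) in formic acid/ether within minutes, whereas a secondary TBS ether and the dioxolanone should be inert on this time scale, so only O4 is unmasked; the alcohol is oxidised without storage.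

**Step 7**
Reactants: 10 (S)-5-allyl-5-[(R)-2-(tert-butyldimethylsilyloxy)-3-hydroxypropyl]-2,2-dimethyl-1,3-dioxolan-4-one
Product: 11 (R)-3-[(S)-4-allyl-2,2-dimethyl-5-oxo-1,3-dioxolan-4-yl]-2-(tert-butyldimethylsilyloxy)propanal
Conditions: Dess–Martin periodinane, CH2Cl2, 0 °C → rt; aq. Na2S2O3/NaHCO3 work-up
Reagents that add atoms: none
Why: Dess–Martin oxidation gives the α-silyloxy aldehyde under near-neutral, non-enolising conditions, so the C5 configuration should be preserved.

**Step 8**
Reactants: 11 (R)-3-[(S)-4-allyl-2,2-dimethyl-5-oxo-1,3-dioxolan-4-yl]-2-(tert-butyldimethylsilyloxy)propanal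
Product: 12 (R)-2-(tert-butyldimethylsilyloxy)-3-[(R)-2,2-dimethyl-5-oxo-4-(2-oxoethyl)-1,3-dioxolan-4-yl]propanal (the 1,6-dialdehyde)
Conditions: O3, CH2Cl2, −78 °C; then PPh3, −78 °C → rt; short silica plug, used at once
Reagents that add atoms: ozone [O-][O+]=O
Why: Ozonolysis of the terminal alkene with reductive work-up gives the C3 aldehyde; the existing aldehyde, silyl ether and dioxolanone are inert to ozone at −78 °C.

**Step 9**
Reactants: 12 (R)-2-(tert-butyldimethylsilyloxy)-3-[(R)-2,2-dimethyl-5-oxo-4-(2-oxoethyl)-1,3-dioxolan-4-yl]propanal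
Product: 13 quinic acid with O1 and the carboxyl joined as the spiro 2,2-dimethyl-1,3-dioxolan-4-one and O5 as TBS ether, 3,4-cis-diol free, configured as in (−)-quinic acid
Conditions: SmI2 (3 equiv, 0.1 M in THF), t-BuOH (3 equiv), THF, −78 → −30 °C, slow addition of 12; aq. NaHCO3
Reagents that add atoms: none
Why: Single-electron transfer from SmI2 (divalent samarium) to the two aldehydes gives ketyl radical anions that are held on trivalent samarium and join carbon to carbon at C3–C4; the closest known reaction is the SmI2 pinacol cyclisation of carbohydrate-derived 1,6-dialdehydes to cis-cyclohexane-1,2-diols, as used for inositols and carbasugars. The cyclohexane is closed by this intramolecular ketyl–carbonyl coupling of the six-carbon chain through a chair-like array. C3 and C4 are both new: their cis relationship should follow from the two oxygens staying bridged by samarium while the bond forms, and the face at C4 is set by the adjacent C5 silyloxy stereocentre, the samarium-bound oxygen taking the position trans to OTBS for steric and dipolar reasons, with C1 too remote to interfere. The step needs chemoselectivity for the aldehydes over the dioxolanone carbonyl and over C5–O cleavage; the large gap in reduction potential at −78 °C without strongly donating additives, and the silyl ether being a poor leaving group, should secure it. It also needs ring closure to outrun simple reduction and intermolecular coupling, which slow addition of dilute dialdehyde and the weak proton donor t-BuOH are meant to ensure.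

**Step 10**
Reactants: 13 quinic acid 1,7-dioxolanone 5-O-TBS ether
Product: 14 quinic acid with O1 and the carboxyl joined as the spiro 2,2-dimethyl-1,3-dioxolan-4-one, 3,4,5-triol free
Conditions: HF·pyridine, pyridine, THF, 0 °C → rt
Reagents that add atoms: none
Why: Buffered fluoride desilylation frees O5 without generating an alkoxide, so O5 should not attack the dioxolanone carbonyl to give the bridged 1,5-lactone.

**Step 11**
Reactants: 15 caffeic acid
Product: 17 (E)-3-[3,4-bis(tert-butyldimethylsilyloxy)phenyl]acrylic acid, via persilylated caffeate 16 (not isolated)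
Conditions: TBSCl (3.3 equiv), imidazole, DMF, rt; then AcOH/THF/H2O (3:1:1), rt
Reagents that add atoms: tert-butyldimethylsilyl chloride C[Si](C)(Cl)C(C)(C)C
Why: Exhaustive silylation followed by selective hydrolysis of the labile silyl ester (aryl silyl ethers survive dilute acetic acid) gives the catechol-protected acid with the E-alkene untouched.

**Step 12**
Reactants: 14 quinic acid 1,7-dioxolanone triol; 17 (E)-3-[3,4-bis(tert-butyldimethylsilyloxy)phenyl]acrylic acid
Product: 20 5-O-[3,4-bis(tert-butyldimethylsilyloxy)cinnamoyl]quinic acid 1,7-dioxolanone (3,4-diol free), via triol 3,4-O-phenylboronate 18 (not isolated), via O5-acylated 3,4-O-phenylboronate 19 (not isolated)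
Conditions: PhB(OH)2 (1.05 equiv), 4 Å MS, CH2Cl2, rt; then 17, EDC·HCl, DMAP, 0 °C → rt; then pinacol, rt
Reagents that add atoms: none
Why: Phenylboronic acid condenses reversibly and preferentially with the cis-3,4-diol to a five-membered boronate (transient boronate protection, as practised on cis-diols of pyranosides), leaving equatorial O5 as the only free hydroxyl for Steglich esterification; transesterification with pinacol then releases the diol under neutral conditions.

**Step 13**
Reactants: 20 5-O-[3,4-bis(tert-butyldimethylsilyloxy)cinnamoyl]quinic acid 1,7-dioxolanone; 21 mono-tert-butyl malonate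
Product: 23 4-O-(3-tert-butoxy-3-oxopropanoyl)-5-O-[3,4-bis(tert-butyldimethylsilyloxy)cinnamoyl]quinic acid 1,7-dioxolanone (O3 free), via tert-butyl malonyl chloride 22 (not isolated)
Conditions: 21, Me2C=C(Cl)NMe2, CH2Cl2, 0 °C; then 20, Ph2BOCH2CH2NH2 (10 mol %), iPr2NEt, MeCN, 0 °C → rt
Reagents that add atoms: none
Why: In borinic acid-catalysed regioselective acylation the diphenylborinate binds the cis-3,4-diol as a tetracoordinate adduct and directs the acyl chloride to the equatorial oxygen O4; the chloride is made under neutral conditions with the Ghosez chloroenamine so that the tert-butyl ester survives.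

**Step 14**
Reactants: 23 4-O-(3-tert-butoxy-3-oxopropanoyl)-5-O-[3,4-bis(tert-butyldimethylsilyloxy)cinnamoyl]quinic acid 1,7-dioxolanone
Product: 25 5-O-caffeoyl-4-O-malonyl-(−)-quinic acid (CNP0286789.1), via catechol-silylated triacid 24 (not isolated)
Conditions: TFA/H2O (9:1), 0 °C → rt; evaporate below 25 °C; then HF·pyridine, pyridine, THF, 0 °C; C18 chromatography
Reagents that add atoms: none
Why: Aqueous trifluoroacetic acid cleaves the tert-butyl ester (loss of isobutene) and hydrolyses the dioxolanone at its acetal carbon to the free C1 hydroxy acid, and HF·pyridine then removes the aryl silyl ethers; both stages are non-basic, which should avoid O4 to O3 acyl migration and cleavage of the malonyl and caffeoyl esters.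

**Compound list**
1 | (R)-5-(hydroxymethyl)dihydrofuran-2(3H)-one | O=C1CC[C@H](CO)O1 | starting material
2 | (R)-5-(trityloxymethyl)dihydrofuran-2(3H)-one | O=C1CC[C@H](COC(c2ccccc2)(c2ccccc2)c2ccccc2)O1 | intermediate
3 | allyl bromide | C=CCBr | starting material
4 | (3S,5R)-3-allyl-5-(trityloxymethyl)dihydrofuran-2(3H)-one | O=C1O[C@@H](COC(c2ccccc2)(c2ccccc2)c2ccccc2)C[C@@H]1CC=C | intermediate
5 | (3S,5R)-3-allyl-3-hydroxy-5-(trityloxymethyl)dihydrofuran-2(3H)-one | O=C1O[C@@H](COC(c2ccccc2)(c2ccccc2)c2ccccc2)C[C@@]1(O)CC=C | intermediate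
6 | lithium (2S,4R)-2-allyl-2,4-dihydroxy-5-(trityloxy)pentanoate | [Li+].[O-]C(=O)[C@](O)(CC=C)C[C@@H](O)COC(c1ccccc1)(c1ccccc1)c1ccccc1 | intermediate
7 | tert-butyldimethylsilyl (2S,4R)-2-allyl-4-(tert-butyldimethylsilyloxy)-2-hydroxy-5-(trityloxy)pentanoate | CC(C)(C)[Si](C)(C)OC(=O)[C@](O)(CC=C)C[C@@H](O[Si](C)(C)C(C)(C)C)COC(c1ccccc1)(c1ccccc1)c1ccccc1 | intermediate
8 | (2S,4R)-2-allyl-4-(tert-butyldimethylsilyloxy)-2-hydroxy-5-(trityloxy)pentanoic acid | OC(=O)[C@](O)(CC=C)C[C@@H](O[Si](C)(C)C(C)(C)C)COC(c1ccccc1)(c1ccccc1)c1ccccc1 | intermediate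
9 | (S)-5-allyl-5-[(R)-2-(tert-butyldimethylsilyloxy)-3-(trityloxy)propyl]-2,2-dimethyl-1,3-dioxolan-4-one | C=CC[C@]1(OC(C)(C)OC1=O)C[C@@H](O[Si](C)(C)C(C)(C)C)COC(c1ccccc1)(c1ccccc1)c1ccccc1 | intermediate
10 | (S)-5-allyl-5-[(R)-2-(tert-butyldimethylsilyloxy)-3-hydroxypropyl]-2,2-dimethyl-1,3-dioxolan-4-one | C=CC[C@]1(OC(C)(C)OC1=O)C[C@@H](O[Si](C)(C)C(C)(C)C)CO | intermediate
11 | (R)-3-[(S)-4-allyl-2,2-dimethyl-5-oxo-1,3-dioxolan-4-yl]-2-(tert-butyldimethylsilyloxy)propanal | C=CC[C@]1(OC(C)(C)OC1=O)C[C@@H](O[Si](C)(C)C(C)(C)C)C=O | intermediate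
12 | (R)-2-(tert-butyldimethylsilyloxy)-3-[(R)-2,2-dimethyl-5-oxo-4-(2-oxoethyl)-1,3-dioxolan-4-yl]propanal | O=CC[C@]1(OC(C)(C)OC1=O)C[C@@H](O[Si](C)(C)C(C)(C)C)C=O | intermediate
13 | quinic acid 1,7-dioxolanone (acetonide of C1-OH and CO2H) 5-O-TBS ether, 3,4-diol free | O[C@@H]1[C@H](O)C[C@]2(OC(C)(C)OC2=O)C[C@H]1O[Si](C)(C)C(C)(C)C | intermediate
14 | quinic acid 1,7-dioxolanone, 3,4,5-triol free | O[C@@H]1[C@H](O)C[C@]2(OC(C)(C)OC2=O)C[C@H]1O | intermediate
15 | caffeic acid | O=C(O)/C=C/c1ccc(O)c(O)c1 | starting material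
16 | tert-butyldimethylsilyl (E)-3-[3,4-bis(tert-butyldimethylsilyloxy)phenyl]acrylate | CC(C)(C)[Si](C)(C)OC(=O)/C=C/c1ccc(O[Si](C)(C)C(C)(C)C)c(O[Si](C)(C)C(C)(C)C)c1 | intermediate
17 | (E)-3-[3,4-bis(tert-butyldimethylsilyloxy)phenyl]acrylic acid | OC(=O)/C=C/c1ccc(O[Si](C)(C)C(C)(C)C)c(O[Si](C)(C)C(C)(C)C)c1 | intermediate
18 | 3,4-O-phenylboronate of triol 14 | c1ccccc1B2O[C@@H]3[C@H](O2)C[C@]4(OC(C)(C)OC4=O)C[C@H]3O | intermediate
19 | 3,4-O-phenylboronate of 14 esterified at O5 with 17 | c1ccccc1B2O[C@@H]3[C@H](O2)C[C@]4(OC(C)(C)OC4=O)C[C@H]3OC(=O)/C=C/c1ccc(O[Si](C)(C)C(C)(C)C)c(O[Si](C)(C)C(C)(C)C)c1 | intermediate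
20 | 5-O-[3,4-bis(tert-butyldimethylsilyloxy)cinnamoyl]quinic acid 1,7-dioxolanone, 3,4-diol free | O[C@@H]1[C@H](O)C[C@]2(OC(C)(C)OC2=O)C[C@H]1OC(=O)/C=C/c1ccc(O[Si](C)(C)C(C)(C)C)c(O[Si](C)(C)C(C)(C)C)c1 | intermediate
21 | mono-tert-butyl malonate | CC(C)(C)OC(=O)CC(=O)O | starting material
22 | tert-butyl malonyl chloride | CC(C)(C)OC(=O)CC(=O)Cl | intermediate
23 | 4-O-(3-tert-butoxy-3-oxopropanoyl)-5-O-[3,4-bis(tert-butyldimethylsilyloxy)cinnamoyl]quinic acid 1,7-dioxolanone | CC(C)(C)OC(=O)CC(=O)O[C@@H]1[C@H](O)C[C@]2(OC(C)(C)OC2=O)C[C@H]1OC(=O)/C=C/c1ccc(O[Si](C)(C)C(C)(C)C)c(O[Si](C)(C)C(C)(C)C)c1 | intermediate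
24 | 5-O-[3,4-bis(tert-butyldimethylsilyloxy)cinnamoyl]-4-O-malonylquinic acid | O=C(O)CC(=O)O[C@@H]1[C@H](O)C[C@@](O)(C(=O)O)C[C@H]1OC(=O)/C=C/c1ccc(O[Si](C)(C)C(C)(C)C)c(O[Si](C)(C)C(C)(C)C)c1 | intermediate
25 | 5-O-caffeoyl-4-O-malonyl-(−)-quinic acid | O=C(O)CC(=O)O[C@@H]1[C@H](O)C[C@@](O)(C(=O)O)C[C@H]1OC(=O)/C=C/c1ccc(O)c(O)c1 | target

**Totals**
Total step count: 14. Longest linear sequence: 13 steps (steps 1–10, 12, 13, 14).

**Steps most likely to fail**

Step 9 (pinacol ring closure). The ring may close on the wrong face at C4, so that the new diol lies cis to O5. The samarium bridge may be lost, giving a trans-diol. The aldehydes may be reduced before the C–C bond forms. The α-silyloxy aldehyde may also epimerise at C5 before it reacts. The fallback sets out from aldehyde 11. Methylenation of the C4 aldehyde with Ph3P=CH2 (THF, −78 → 0 °C) would give the 1,6-diene (S)-5-allyl-5-[(R)-2-(tert-butyldimethylsilyloxy)but-3-enyl]-2,2-dimethyl-1,3-dioxolan-4-one F1. Ring-closing metathesis with the second-generation Grubbs catalyst RuCl2(=CHPh)(H2IMes)(PCy3) in CH2Cl2 at 40 °C would close the cyclohexene with a C3=C4 double bond, the 3,4-didehydro-3,4-dideoxy analogue of 13, F2. Dihydroxylation with OsO4 (cat.) and N-methylmorpholine N-oxide in acetone/H2O should occur anti to the allylic C5 silyloxy group and give the same cis-3,4-diol, so the route is rejoined at 13.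

Step 13 (O4 malonylation). Acylation may occur at axial O3 or at both oxygens. The amine base may turn the malonyl chloride into a ketene that oligomerises. The base may also promote acyl migration between O5, O4 and O3. The fallback sets out from diol 20. Heating with Bu2SnO (toluene, 80 °C, 4 Å MS) would give the 3,4-O-dibutylstannylene acetal of 20, F3. This acetal would be treated with acid chloride 22 (made as in step 13) in CH2Cl2 at 0 °C without any amine base. Tin acetals of cis-diols are acylated at the equatorial oxygen, so the route is rejoined at 23.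

Step 12 (boronate-masked esterification of O5). The boronate may exchange during the carbodiimide coupling and expose O4 to acylation. The caffeoyl group may shift from O5 to O4 when the boronate is removed. The fallback sets out from diol 13, with O5 still silylated. Chloroacetic anhydride and pyridine (CH2Cl2, 0 °C) would give the 3,4-bis-O-chloroacetate of 13, F4. HF·pyridine would remove the silyl group to give the 3,4-bis-O-chloroacetyl O5 alcohol F5. Esterification with 17 (EDC·HCl, DMAP) would give the 3,4-bis-O-chloroacetyl 5-O-cinnamoyl ester F6. Thiourea with NaHCO3 and Bu4NI in THF at 55 °C removes chloroacetates selectively in the presence of other esters, so the route is rejoined at 20.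

**Further compounds**
F1 | step 9 | (S)-5-allyl-5-[(R)-2-(tert-butyldimethylsilyloxy)but-3-enyl]-2,2-dimethyl-1,3-dioxolan-4-one | C=CC[C@]1(OC(C)(C)OC1=O)C[C@@H](O[Si](C)(C)C(C)(C)C)C=C
F2 | step 9 | 3,4-didehydro-3,4-dideoxy analogue of 13 (cyclohexene, C5 OTBS, C1 spiro-dioxolanone) | C1=CC[C@]2(OC(C)(C)OC2=O)C[C@H]1O[Si](C)(C)C(C)(C)C
F3 | step 13 | 3,4-O-dibutylstannylene acetal of 20 | CCCC[Sn]1(CCCC)O[C@@H]2[C@H](O1)C[C@]3(OC(C)(C)OC3=O)C[C@H]2OC(=O)/C=C/c2ccc(O[Si](C)(C)C(C)(C)C)c(O[Si](C)(C)C(C)(C)C)c2
F4 | step 12 | 3,4-bis-O-chloroacetate of 13 | O=C(CCl)O[C@@H]1[C@H](OC(=O)CCl)C[C@]2(OC(C)(C)OC2=O)C[C@H]1O[Si](C)(C)C(C)(C)C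
F5 | step 12 | 3,4-bis-O-chloroacetyl quinic acid 1,7-dioxolanone, O5 free | O=C(CCl)O[C@@H]1[C@H](OC(=O)CCl)C[C@]2(OC(C)(C)OC2=O)C[C@H]1O
F6 | step 12 | 3,4-bis-O-chloroacetyl-5-O-[3,4-bis(tert-butyldimethylsilyloxy)cinnamoyl]quinic acid 1,7-dioxolanone | O=C(CCl)O[C@@H]1[C@H](OC(=O)CCl)C[C@]2(OC(C)(C)OC2=O)C[C@H]1OC(=O)/C=C/c1ccc(O[Si](C)(C)C(C)(C)C)c(O[Si](C)(C)C(C)(C)C)c1
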